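## Structural features

Labdane numbering is used for atoms throughout; systematic names of intermediates carry their own locants. The target is a trans-fused decalin. Ring A (C1–C5, C10) is a saturated cyclohexane with a gem-dimethyl group at C4. Ring B (C5–C10) is a cyclohexenone with the ketone at C7, a tetrasubstituted C8=C9 double bond (C17 methyl on C8, side chain on C9) and an acetate on C6.

Three stereocenters are contiguous at the ring fusion: the quaternary C10 (methyl β), C5 (H α) and C6 (acetate β); the descriptors are 5S,6S,10S. The 6β-acetate is axial and syn to both the C10 methyl and the 4β-methyl. The fourth stereocenter, C13 (R), is a tertiary vinyl carbinol five bonds from the ring and cannot be controlled from it.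

Fragile groups are the α-acetoxy ketone (C6 can epimerise by enolisation and the acetyl group can migrate), the tertiary allylic alcohol (ionisation, oxidative transposition) and the terminal vinyl group (no late hydrogenation).

The real difficulty is threefold: the quaternary C10 in a ring B that is substituted on every carbon; the axial C6–O bond next to a ketone, which is best reached by delivering hydrogen, not oxygen, to C6 from the open α face; and the remote C13.

The key step exploits the substitution pattern of ring B. C6 (oxygen) and C9 (side-chain attachment) are para to each other, C8 and C10 each carry a methyl and flank C9, and C5–C10 is the ring fusion. This is the pattern of 2,6-dimethyl-1,4-benzoquinone. One of its C=C bonds becomes the C5–C10 fusion, and the four carbons of ring A (C1–C4, with both methyls on C4) are added to it as a diene. The C7 ketone then comes from C9 by a 1,3-oxygen shift, which the attachment of the side chain at a C9 carbonyl provides.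

## Logic of the disconnections

17 ⇒ 16. Only the O–Si bond at C13 is cut. The tertiary allylic alcohol would itself undergo oxidative transposition in the chromium step, so it must be masked until the end. The gain is a precursor with no free allylic alcohol. The demand is a non-basic desilylation that leaves the epimerisable C6 untouched.

16 ⇒ 15. The C7=O bond and the C8=C9 double bond are traced back to a C9–OH bond and a C7=C8 double bond (1,3-oxidative transposition). The cut is made here because it moves the ring-B carbonyl to C9, where a carbon nucleophile can deliver the side chain. It also means the C6 acetate never sits next to a ketone until the last oxidation. The gain is that C9 becomes a disposable stereocenter. The demand is a suprafacial shift of the chromate ester without ionisation of the allylic system.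

15 ⇒ 14 ⇒ 6 + 12. The acetyl C–O bond at C6 is cut, then the C9–C11 bond. This is the convergent cut: it separates the remote C13 stereocenter into a chiral-pool fragment and leaves a bicyclic hydroxy-enone. The gain is two fragments of similar size, each with its stereochemistry settled independently. The demands are 1,2-addition to a neopentylic enone carbonyl and acetylation of the secondary C6–OH in the presence of the tertiary C9–OH.

6 ⇒ 5 ⇒ 4. The C–H bonds at C2 and C3 and the C6–H bond are cut (hydrogenation, hydride addition). C6 is set by hydride arriving anti to the two syn-axial methyls, the one mode that puts oxygen β. The gain is an ene-dione with only two stereocenters. The demands are discrimination between the C6 and C9 carbonyls and between the isolated C2=C3 and the conjugated C7=C8 double bonds.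

4 ⇒ 3. The C5–H bond is cut and re-formed on the other face (epimerisation α to the C6 carbonyl). This converts the cis fusion that a cycloaddition must give into the trans fusion of the target. The gain is that the key step need control only C10. The demand is that the trans isomer be reachable by equilibration or kinetic protonation.

3 ⇒ 1 + 2 (key disconnection). The C1–C10 and C4–C5 bonds are cut. This removes ring A, the quaternary C10 and the gem-dimethyl carbon in one operation and leaves two achiral commercial compounds. The gain is the largest of the route: a bicyclic ene-dione with every ring-B handle in place goes back to a symmetric dienophile and a C6 diene. The demand is a regio- and enantioselective cycloaddition with a diene that is reluctant to adopt the s-cis conformation.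

12 ⇒ 10 ⇒ 9 ⇒ 8 ⇒ 7. The C–I bond is traced to a C–CO2H bond (one carbon excised), the acid to the aldehyde, the aldehyde C=O to the trisubstituted C6=C7 double bond of 7, and the O–Si bond to the free alcohol. The C13 stereocenter is bought, not made. The gain is a four-step fragment synthesis with no stereochemical operation. The demands are ozonolysis of the trisubstituted alkene in the presence of the vinyl group and a radical decarboxylation that tolerates it.

## Other disconnections considered

Alternative 1: This is the route that comes to mind first, semisynthesis by late oxygenation of a preformed labdane. The cut is at the C7=O and C6–O bonds. Forward, (−)-sclareol A1 is dehydrated to (13R)-labda-8,14-dien-13-ol A2, oxidised at the allylic C7 to (13R)-13-hydroxylabda-8,14-dien-7-one A3, and acetoxylated at C6 through the enolate or with Mn(OAc)3. An electrophilic oxygen reagent should approach the C6 enolate from the α face, away from the C10 and 4β methyls. The expected product is therefore the 6α-acetate A4, the C6 epimer of the target. Correcting it needs a redox detour through a 6,7-dioxygenated ring. In addition, dehydration of the C8 carbinol competes with ionisation of the C13 vinyl carbinol, and the allylic oxidation must choose C7 over C11. The chosen plan sets C6 by hydride delivery before any C7 ketone exists.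

Alternative 2: The cut is at C4–C5 and C9–C10, closing both rings by cation–olefin bicyclisation of (3R,6E,10E)-geranyllinalool A5 (or a C13-protected form) to A2. The tertiary allylic C13–O bond should ionise more easily than the terminal trisubstituted alkene is protonated. The absolute configuration at C5/C10 would have to come from a chiral proton source working against a remote stereocenter. Termination is expected to give mixtures of C7-, C8- and C8(17)-olefins. The route also converges on A2 and so inherits both late oxidations and the C6 problem of Alternative 1, with no gain in step economy.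

Alternative 3: The cut is at C9–C11 with the C7 ketone already present. Forward, the C9 enol triflate A7 of 6β-acetoxy-8-methyl-decalin-7,9-dione A6 is cross-coupled (sp2–sp3) with the organozinc derived from 12. In A6 the C6 stereocenter is α to a β-diketone carbonyl and should epimerise, with acetyl migration, under the basic conditions of triflation and coupling. Triflation is expected at the less hindered C7 oxygen and not at the neopentylic C9 oxygen, which puts the leaving group on the wrong carbon. A6 would still need its own asymmetric synthesis. The chosen plan joins the chain by carbonyl addition at C9 and makes the C7 ketone last.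

Key step: step 1

Assumption: the target is read as (5S,6S,10S,13R), i.e. the 6β-acetate of the normal labdane series with 13R. The sense of induction of the oxazaborolidinium catalyst in step 1 is assigned by analogy with other quinone cycloadditions; if it were the opposite, the enantiomeric catalyst would be used with nothing else changed.

Locant mapping for 3–6: naphthalene positions 1, 2, 3, 4, 4a, 5, 6, 7, 8, 8a are labdane C9, C8, C7, C6, C5, C4, C3, C2, C1, C10.

## Route

Step 1
Reactants: 1 2,6-dimethyl-1,4-benzoquinone; 2 4-methylpenta-1,3-diene
Product: 3 (4aR,8aS)-2,5,5,8a-tetramethyl-4a,5,8,8a-tetrahydronaphthalene-1,4-dione (cis-fused adduct)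
Conditions: 2 (5 equiv), (R)-3,3-diphenyl-1-(o-tolyl)tetrahydropyrrolo[1,2-c][1,3,2]oxazaborole (20 mol %) activated with Tf2NH (18 mol %), CH2Cl2, −78 to −20 °C
Reagents that add atoms: none
Why: The protonated oxazaborolidine should bind the quinone at the C6 carbonyl oxygen (the carbonyl flanked by two C–H groups, the more basic and less hindered one), which makes the methyl-bearing β-carbon C10 the most electrophilic site. The reaction is a Lewis-acid-catalysed, normal-electron-demand Diels–Alder cycloaddition of the type known for quinones with simple dienes, concerted but asynchronous: the unsubstituted CH2 terminus of the diene (largest HOMO coefficient, C1) bonds in advance to C10 and the dimethyl-substituted terminus (C4) closes onto the unhindered C5. Ring A is closed in one suprafacial [4+2] event that forms C1–C10 and C4–C5. The quaternary C10 is set by the catalyst, which shields one face of the coordinated enone; C5 necessarily arises cis to the C10 methyl and is corrected in step 2. Regioselectivity is the one selectivity the substrates must supply, and electronics (nucleophilic terminus to the β-carbon of the activated carbonyl) and sterics (the CMe2 terminus to the C–H carbon) point the same way. Site selectivity does not arise because the two quinone double bonds are equivalent, and endo/exo selectivity does not arise because C4 carries two identical methyls. The weak point is the low s-cis population of a diene with a Z-terminal methyl, answered by excess diene, a strongly activating catalyst and a temperature ramp.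

Step 2
Reactants: 3 (4aR,8aS)-2,5,5,8a-tetramethyl-4a,5,8,8a-tetrahydronaphthalene-1,4-dione
Product: 4 (4aS,8aS)-2,5,5,8a-tetramethyl-4a,5,8,8a-tetrahydronaphthalene-1,4-dione (trans-fused)
Conditions: DBU (0.2 equiv), toluene, 23 °C; unconverted 3 separated and resubmitted
Reagents that add atoms: none
Why: Base-mediated epimerisation through the dienolate: C5–H is α to the C6 carbonyl of an ene-dione and exchanges readily, aromatisation is blocked by the quaternary C10, and both equilibration towards the trans-fused ring system and reprotonation anti to the C10 methyl should funnel the material to the trans isomer.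

Step 3
Reactants: 4 (4aS,8aS)-2,5,5,8a-tetramethyl-4a,5,8,8a-tetrahydronaphthalene-1,4-dione
Product: 5 (4R,4aS,8aS)-4-hydroxy-2,5,5,8a-tetramethyl-4a,5,8,8a-tetrahydronaphthalen-1(4H)-one
Conditions: NaBH4 (1.0 equiv), CeCl3·7H2O (1.1 equiv), MeOH, −78 °C
Reagents that add atoms: none
Why: Luche 1,2-reduction; the C9 carbonyl is neopentylic (between the quaternary C10 and the methyl-bearing C8), so hydride should take the C6 carbonyl, and it should arrive from the α face, anti to the syn-axial C10 and 4β methyls, giving the axial 6β-alcohol.

Step 4
Reactants: 5 (4R,4aS,8aS)-4-hydroxy-2,5,5,8a-tetramethyl-4a,5,8,8a-tetrahydronaphthalen-1(4H)-one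
Product: 6 (4R,4aS,8aS)-4-hydroxy-2,5,5,8a-tetramethyl-4a,5,6,7,8,8a-hexahydronaphthalen-1(4H)-one
Conditions: H2 (1–3 atm), RhCl(PPh3)3 (5 mol %), benzene/EtOH, 23 °C
Reagents that add atoms: none
Why: Homogeneous rhodium-catalysed hydrogenation discriminates by substitution: the isolated cis-disubstituted C2=C3 bond should be reduced while the trisubstituted, conjugated C7=C8 bond stays; no stereocenter is created.

Step 5
Reactants: 7 (R)-(−)-linalool [(3R)-3,7-dimethylocta-1,6-dien-3-ol]
Product: 8 (R)-triethyl[(3,7-dimethylocta-1,6-dien-3-yl)oxy]silane
Conditions: TESOTf (1.2 equiv), 2,6-lutidine (1.5 equiv), CH2Cl2, −78 to 0 °C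
Reagents that add atoms: triethylsilyl trifluoromethanesulfonate, CC[Si](CC)(CC)OS(=O)(=O)C(F)(F)F
Why: Silylation of a tertiary alcohol with a silyl triflate; the C13 stereocenter is taken from the chiral pool and is not touched here or later.

Step 6
Reactants: 8 (R)-triethyl[(3,7-dimethylocta-1,6-dien-3-yl)oxy]silane
Product: 9 (R)-4-methyl-4-[(triethylsilyl)oxy]hex-5-enal
Conditions: O3 (1.0 equiv, Sudan Red 7B endpoint), CH2Cl2/MeOH, −78 °C; then Me2S
Reagents that add atoms: ozone, [O-][O+]=O
Why: Ozonolysis with reductive work-up; the electron-rich trisubstituted alkene should react well ahead of the monosubstituted vinyl group, which is also deactivated and shielded by the adjacent silyloxy-bearing quaternary carbon.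

Step 7
Reactants: 9 (R)-4-methyl-4-[(triethylsilyl)oxy]hex-5-enal
Product: 10 (R)-4-methyl-4-[(triethylsilyl)oxy]hex-5-enoic acid
Conditions: NaClO2, NaH2PO4, 2-methyl-2-butene, t-BuOH/H2O, 0 to 23 °C
Reagents that add atoms: sodium chlorite, [Na+].[O-]Cl=O
Why: Pinnick oxidation; the buffered chlorite conditions with an alkene scavenger should spare the vinyl group and the tertiary silyl ether.

Step 8
Reactants: 10 (R)-4-methyl-4-[(triethylsilyl)oxy]hex-5-enoic acid
Product: 12 (R)-triethyl[(5-iodo-3-methylpent-1-en-3-yl)oxy]silane, via Barton ester 11 (not isolated)
Conditions: 1-hydroxypyridine-2(1H)-thione, DCC, CH2Cl2, 0 °C, dark; then CHI3, benzene, hν (tungsten lamp), 40 °C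
Reagents that add atoms: iodoform, IC(I)I; 1-hydroxypyridine-2(1H)-thione, ON1C=CC=CC1=S (atoms retained in 11 only)
Why: Barton decarboxylative iodination: the thiohydroxamate ester fragments to a primary radical that abstracts iodine from iodoform; the radical is a pent-4-enyl radical, for which neither the 4-exo nor the 5-endo cyclisation onto the vinyl group should compete, and the excised carbon gives the two-carbon spacing C11–C12 that the target needs.

Step 9
Reactants: 12 (R)-triethyl[(5-iodo-3-methylpent-1-en-3-yl)oxy]silane; 6 (4R,4aS,8aS)-4-hydroxy-2,5,5,8a-tetramethyl-4a,5,6,7,8,8a-hexahydronaphthalen-1(4H)-one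
Product: 14 (6β,13R)-13-[(triethylsilyl)oxy]labda-7,14-diene-6,9-diol (5S,10S; C9 epimers), via organolithium 13 (not isolated)
Conditions: 12 (2.3 equiv), t-BuLi (4.6 equiv), Et2O/pentane, −78 °C; then 6 in THF, −78 to 0 °C; H2O
Reagents that add atoms: none
Why: Iodine–lithium exchange followed by 1,2-addition of the primary alkyllithium to the enone carbonyl, as in additions to 2,6,6-trisubstituted cyclohex-2-enones; the first equivalent deprotonates the C6 hydroxyl, the carbonyl has no α-hydrogen so enolisation cannot compete, and the new C9 configuration is irrelevant because both epimers converge in step 11.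

Step 10
Reactants: 14 (6β,13R)-13-[(triethylsilyl)oxy]labda-7,14-diene-6,9-diol
Product: 15 (6β,13R)-9-hydroxy-13-[(triethylsilyl)oxy]labda-7,14-dien-6-yl acetate (5S,10S; C9 epimers)
Conditions: Ac2O (3 equiv), DMAP (0.3 equiv), Et3N, CH2Cl2, 23 to 40 °C
Reagents that add atoms: acetic anhydride, CC(=O)OC(C)=O
Why: DMAP-catalysed acetylation; the axial secondary C6 hydroxyl is hindered but far more accessible than the tertiary C9 hydroxyl wedged between the quaternary C10 and C8, and C13 is silylated, so only C6 should be acylated, at a stage where C6 cannot epimerise.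

Step 11
Reactants: 15 (6β,13R)-9-hydroxy-13-[(triethylsilyl)oxy]labda-7,14-dien-6-yl acetate
Product: 16 (5S,6S,10S,13R)-7-oxo-13-[(triethylsilyl)oxy]labda-8,14-dien-6-yl acetate
Conditions: pyridinium chlorochromate [C5H5NH][CrO3Cl] (3 equiv), 4 Å molecular sieves, CH2Cl2, 23 °C
Reagents that add atoms: pyridinium chlorochromate, c1cc[nH+]cc1.[O-][Cr](=O)(=O)Cl
Why: Babler–Dauben oxidative transposition: the chromate ester of the tertiary allylic alcohol shifts suprafacially ([3,3]) to C7 and the secondary chromate collapses to the ketone, which gives the tetrasubstituted C8=C9 enone from either C9 epimer; C6 is not involved, and the silyl ether keeps the C13 vinyl carbinol out of the same reaction.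

Step 12
Reactants: 16 (5S,6S,10S,13R)-7-oxo-13-[(triethylsilyl)oxy]labda-8,14-dien-6-yl acetate
Product: 17 (5S,6S,10S,13R)-13-hydroxy-7-oxolabda-8,14-dien-6-yl acetate (target, CNP0328351.1)
Conditions: HF·pyridine, pyridine, THF, 0 to 23 °C
Reagents that add atoms: none
Why: Fluoride-mediated cleavage of the tertiary silyl ether under buffered, non-basic conditions, which should leave the acetate and the epimerisable α-acetoxy ketone untouched.

## Compound list

1 | 2,6-dimethyl-1,4-benzoquinone | CC1=CC(=O)C=C(C)C1=O | starting material
2 | 4-methylpenta-1,3-diene | C=CC=C(C)C | starting material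
3 | (4aR,8aS)-2,5,5,8a-tetramethyl-4a,5,8,8a-tetrahydronaphthalene-1,4-dione (cis-fused) | O=C1C(C)=CC(=O)[C@@H]2C(C)(C)C=CC[C@]12C | intermediate
4 | (4aS,8aS)-2,5,5,8a-tetramethyl-4a,5,8,8a-tetrahydronaphthalene-1,4-dione (trans-fused) | O=C1C(C)=CC(=O)[C@H]2C(C)(C)C=CC[C@]12C | intermediate
5 | (4R,4aS,8aS)-4-hydroxy-2,5,5,8a-tetramethyl-4a,5,8,8a-tetrahydronaphthalen-1(4H)-one | O=C1C(C)=C[C@@H](O)[C@H]2C(C)(C)C=CC[C@]12C | intermediate
6 | (4R,4aS,8aS)-4-hydroxy-2,5,5,8a-tetramethyl-4a,5,6,7,8,8a-hexahydronaphthalen-1(4H)-one | O=C1C(C)=C[C@@H](O)[C@H]2C(C)(C)CCC[C@]12C | intermediate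
7 | (R)-(−)-linalool, (3R)-3,7-dimethylocta-1,6-dien-3-ol | C=C[C@](C)(O)CCC=C(C)C | starting material
8 | (R)-triethyl[(3,7-dimethylocta-1,6-dien-3-yl)oxy]silane | C=C[C@](C)(O[Si](CC)(CC)CC)CCC=C(C)C | intermediate
9 | (R)-4-methyl-4-[(triethylsilyl)oxy]hex-5-enal | C=C[C@](C)(O[Si](CC)(CC)CC)CCC=O | intermediate
10 | (R)-4-methyl-4-[(triethylsilyl)oxy]hex-5-enoic acid | C=C[C@](C)(O[Si](CC)(CC)CC)CCC(=O)O | intermediate
11 | 2-thioxopyridin-1(2H)-yl (R)-4-methyl-4-[(triethylsilyl)oxy]hex-5-enoate (Barton ester) | C=C[C@](C)(O[Si](CC)(CC)CC)CCC(=O)ON1C=CC=CC1=S | intermediate (not isolated)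
12 | (R)-triethyl[(5-iodo-3-methylpent-1-en-3-yl)oxy]silane | C=C[C@](C)(O[Si](CC)(CC)CC)CCI | intermediate
13 | {(3R)-3-methyl-3-[(triethylsilyl)oxy]pent-4-en-1-yl}lithium | C=C[C@](C)(O[Si](CC)(CC)CC)CC[Li] | intermediate (not isolated)
14 | (6β,13R)-13-[(triethylsilyl)oxy]labda-7,14-diene-6,9-diol (5S,10S; C9 configuration not defined) | C=C[C@](C)(O[Si](CC)(CC)CC)CCC1(O)C(C)=C[C@@H](O)[C@H]2C(C)(C)CCC[C@]12C | intermediate
15 | (6β,13R)-9-hydroxy-13-[(triethylsilyl)oxy]labda-7,14-dien-6-yl acetate (5S,10S; C9 configuration not defined) | C=C[C@](C)(O[Si](CC)(CC)CC)CCC1(O)C(C)=C[C@@H](OC(C)=O)[C@H]2C(C)(C)CCC[C@]12C | intermediate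
16 | (5S,6S,10S,13R)-7-oxo-13-[(triethylsilyl)oxy]labda-8,14-dien-6-yl acetate | C=C[C@](C)(O[Si](CC)(CC)CC)CCC1=C(C)C(=O)[C@@H](OC(C)=O)[C@H]2C(C)(C)CCC[C@]12C | intermediate
17 | (5S,6S,10S,13R)-13-hydroxy-7-oxolabda-8,14-dien-6-yl acetate | C=C[C@](C)(O)CCC1=C(C)C(=O)[C@@H](OC(C)=O)[C@H]2C(C)(C)CCC[C@]12C | target

## Step count and least certain steps

Total step count: 12. Longest linear sequence: 8 (steps 1–4 and 9–12; the side-chain branch, steps 5–8 and 9–12, is also 8).

Step 1 (key step). The most likely failure is a slow cycloaddition, because the diene must reach the s-cis conformation against its Z-terminal methyl. At the temperatures then needed, facial discrimination by the catalyst erodes, and acid-induced oligomerisation of the diene or stepwise (2+2) or (3+2) addition to the quinone can take over. Fallback, setting out from 1 and 2: the cycloaddition is run without catalyst under high pressure (about 12 kbar, CH2Cl2, 23 °C). This gives the racemic adduct, i.e. 3 together with its mirror image (4aS,8aR)-2,5,5,8a-tetramethyl-4a,5,8,8a-tetrahydronaphthalene-1,4-dione F1. Epimerisation as in step 2 then gives 4 together with (4aR,8aR)-2,5,5,8a-tetramethyl-4a,5,8,8a-tetrahydronaphthalene-1,4-dione F2. The enantiomers are separated by preparative chromatography on a chiral stationary phase, and the route is rejoined at 4.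

Step 2. The most likely failure is an incomplete or unfavourable cis/trans equilibrium, since the interaction of the equatorial C4 methyl with the C6 carbonyl in the trans isomer offsets part of its advantage; slow side reactions of the dienolate on long exposure to base are a second concern. Fallback, setting out from 3 (or any mixture of 3 and 4): soft enolisation with TBSOTf/Et3N, which can occur only towards C5, gives (S)-4-[(tert-butyldimethylsilyl)oxy]-2,5,5,8a-tetramethyl-8,8a-dihydronaphthalen-1(5H)-one F3. Fluoride-induced desilylation with kinetic protonation (Bu4NF, AcOH, THF, −78 °C) should then deliver the proton to C5 from the face anti to the C10 methyl, and the route is rejoined at 4.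

Step 11. The most likely failure is ionisation of the tertiary allylic chromate in place of the concerted shift. That would allow participation of the neighbouring C6 acetate (acetoxonium formation, acetyl migration between C6 and C7) or elimination towards C11. Acid-induced loss of the silyl ether would also expose the C13 carbinol to the same oxidation. Fallback, setting out from 15: a redox-neutral 1,3-transposition with catalytic Ph3SiOReO3 (Et2O, −50 to 0 °C), driven by formation of the tetrasubstituted alkene, gives (6β,13R)-7-hydroxy-13-[(triethylsilyl)oxy]labda-8,14-dien-6-yl acetate F4 (C7 epimers). Oxidation of this secondary allylic alcohol with MnO2 (CH2Cl2, 23 °C) rejoins the route at 16.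

Step 9. The most likely failure is incomplete addition to the neopentylic carbonyl once the neighbouring hydroxyl is a lithium alkoxide (aggregation, consumption of the fragment as a base), leaving 6 or diverting to 1,4-addition. Fallback, setting out from 6: the hydroxyl is acetylated first (Ac2O, DMAP, Et3N) to give (1R,4aS,8aS)-3,4a,8,8-tetramethyl-4-oxo-1,4,4a,5,6,7,8,8a-octahydronaphthalen-1-yl acetate F5. The organocerium reagent made from 13 and anhydrous CeCl3 (1.3 equiv, THF, −78 °C), which adds to ketones faster than to esters, is then used. This rejoins the route directly at 15 and bypasses 14.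

Step 8. The most likely failure is inefficient iodine-atom transfer (pyridylthio transfer to the radical, or addition of thiyl radicals to the vinyl group) together with loss of the light-sensitive iodide. Fallback, setting out from 9: the aldehyde is converted with TIPSOTf/Et3N into triethyl{[(3R)-3-methyl-6-[(triisopropylsilyl)oxy]hexa-1,5-dien-3-yl]oxy}silane F6. Ozonolysis of the electron-rich enol ether double bond (O3, 1 equiv, −78 °C; Me2S) gives (R)-3-methyl-3-[(triethylsilyl)oxy]pent-4-enal F7. Reduction with NaBH4 gives (R)-3-methyl-3-[(triethylsilyl)oxy]pent-4-en-1-ol F8. Appel iodination (I2, PPh3, imidazole) rejoins the route at 12.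

## Further compounds

F1 | step 1 | (4aS,8aR)-2,5,5,8a-tetramethyl-4a,5,8,8a-tetrahydronaphthalene-1,4-dione | O=C1C(C)=CC(=O)[C@H]2C(C)(C)C=CC[C@@]12C
F2 | step 1 | (4aR,8aR)-2,5,5,8a-tetramethyl-4a,5,8,8a-tetrahydronaphthalene-1,4-dione | O=C1C(C)=CC(=O)[C@@H]2C(C)(C)C=CC[C@@]12C
F3 | step 2 | (S)-4-[(tert-butyldimethylsilyl)oxy]-2,5,5,8a-tetramethyl-8,8a-dihydronaphthalen-1(5H)-one | O=C1C(C)=CC(O[Si](C)(C)C(C)(C)C)=C2C(C)(C)C=CC[C@]12C
F4 | step 11 | (6β,13R)-7-hydroxy-13-[(triethylsilyl)oxy]labda-8,14-dien-6-yl acetate (C7 epimers) | C=C[C@](C)(O[Si](CC)(CC)CC)CCC1=C(C)C(O)[C@@H](OC(C)=O)[C@H]2C(C)(C)CCC[C@]12C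
F5 | step 9 | (1R,4aS,8aS)-3,4a,8,8-tetramethyl-4-oxo-1,4,4a,5,6,7,8,8a-octahydronaphthalen-1-yl acetate | O=C1C(C)=C[C@@H](OC(C)=O)[C@H]2C(C)(C)CCC[C@]12C
F6 | step 8 | triethyl{[(3R)-3-methyl-6-[(triisopropylsilyl)oxy]hexa-1,5-dien-3-yl]oxy}silane | C=C[C@](C)(O[Si](CC)(CC)CC)CC=CO[Si](C(C)C)(C(C)C)C(C)C
F7 | step 8 | (R)-3-methyl-3-[(triethylsilyl)oxy]pent-4-enal | C=C[C@](C)(O[Si](CC)(CC)CC)CC=O
F8 | step 8 | (R)-3-methyl-3-[(triethylsilyl)oxy]pent-4-en-1-ol | C=C[C@](C)(O[Si](CC)(CC)CC)CCO
A1 | alternative 1 | (−)-sclareol | C=C[C@](C)(O)CC[C@H]1[C@](C)(O)CC[C@H]2C(C)(C)CCC[C@]12C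
A2 | alternative 1 | (13R)-labda-8,14-dien-13-ol | C=C[C@](C)(O)CCC1=C(C)CC[C@H]2C(C)(C)CCC[C@]12C
A3 | alternative 1 | (13R)-13-hydroxylabda-8,14-dien-7-one | C=C[C@](C)(O)CCC1=C(C)C(=O)C[C@H]2C(C)(C)CCC[C@]12C
A4 | alternative 1 | (5S,6R,10S,13R)-13-hydroxy-7-oxolabda-8,14-dien-6-yl acetate (6α-acetate, C6 epimer of the target) | C=C[C@](C)(O)CCC1=C(C)C(=O)[C@H](OC(C)=O)[C@H]2C(C)(C)CCC[C@]12C
A5 | alternative 2 | (3R,6E,10E)-geranyllinalool | C=C[C@](C)(O)CC/C=C(\C)CC/C=C(\C)CCC=C(C)C
A6 | alternative 3 | (5S,6S,10S)-6-acetoxy-8-methyl-decalin-7,9-dione fragment, (1S,4aS,8aS)-3,4a,8,8-tetramethyl-2,4-dioxodecahydronaphthalen-1-yl acetate (C3 not defined) | O=C1C(C)C(=O)[C@@H](OC(C)=O)[C@H]2C(C)(C)CCC[C@]12C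
A7 | alternative 3 | (1S,4aS,8aS)-3,4a,8,8-tetramethyl-2-oxo-4-{[(trifluoromethyl)sulfonyl]oxy}-1,2,4a,5,6,7,8,8a-octahydronaphthalen-1-yl acetate (C9 enol triflate) | FC(F)(F)S(=O)(=O)OC1=C(C)C(=O)[C@@H](OC(C)=O)[C@H]2C(C)(C)CCC[C@]12C
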